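I cannot read the loss of target from the rising limb, where making and loss overlap, so I draw the whole curve first and take the loss from its tail.

| flask | starting material | free catalyst | remark | time |
|---|---|---|---|---|
| autumn | 0.050 M | 0.18 mM | run made earlier |  |
| dawn | 0.025 M | 0.18 mM | run made earlier |  |
| midnight | 0.038 M | 0.18 mM | run made earlier |  |
| oak | 0.050 M (fed, over 2.00 min) | 0.18 mM | a stirred flask in which starting material is dosed at a steady rate over 2.00 min without added volume, worked up at 4.0 min | 4.0 min |
| alder | 0.050 M | 0.18 mM | a single well-mixed tank run continuously and read at steady state, 4.0 min in it on average |  |
| ash | 0.050 M | 0.18 mM | everything together in a closed stirred flask, run for 4.0 min | 4.0 min |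

- autumn (time / min: target / %): 0.833: 31; 1.50: 42; 2.50: 41; 3.00: 35; 4.00: 27
- dawn (time / min: target / %): 1.00: 39; 2.00: 46; 3.00: 35; 4.00: 23; 5.00: 13
- midnight (time / min: target / %): 0.417: 22; 0.667: 30; 1.33: 40; 2.50: 38; 5.00: 17

(readings scatter by 1.5 percentage points)

- the stated concentrations are those of everything mixed, before any reaction; amounts are the same in each set-up
- the analysis behind the earlier runs scatters by 1.5 percentage points, standard deviation
- the feed brings no volume worth counting
- the earlier runs were made in a closed, stirred flask

- the set-up with the highest amount of target at the outlet or at the end, in percent of the starting material put in ("none" if the first two lie within 2 percentage points) (oak / alder / ash / none)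
- amount of target at the outlet or at the end, in percent of the starting material put in, oak
- amount of target at the outlet or at the end, in percent of the starting material put in, alder
- amount of target at the outlet or at the end, in percent of the starting material put in, ash

1. Start: in the dawn run, target rises at about 0.390 min⁻¹ of the charge per minute up to its first reading.

2. Knee: the dawn readings top out at 46% at 2.00 min, near where making and loss are equal.

3. Tail: from 4.00 min to 5.00 min, dawn falls from 23% to 13%. Taken as first-order, that is a loss constant of 0.571 min⁻¹, so the target lifetime, the mean time target survives once made, is 1.75 min, and the curve runs towards zero.

4. Making: adding the triangle of loss to the first dawn reading, about 50.1% of the charge has reacted after 1.00 min, and adding the loss over the area under both dawn segments to the second reading, about 81.4% after 2.00 min. The fraction of starting material left therefore falls with a mean constant of 0.696 min⁻¹ over the first interval and a higher one of 0.985 min⁻¹ over the second, so in my reckoning starting material does not fall first-order, and each constant is only a mean over its own interval.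

5. My reckoning for alder: with a mean stay of 4.0 min and the constant of the second interval, about 79.8% is converted, which puts about 10.1 mM of starting material in the tank, between the 12.5 mM and 4.66 mM that I reckon for dawn across that interval, and dividing by one plus stay over lifetime leaves 24.3% as target.

6. My reckoning for oak and ash: oak's charge has a mean age of 3.00 min, where autumn reads 35%, and ash repeats autumn, which reads 27% at 4.00 min. So I expect oak to be higher than the others.

7. The forecast picks oak, with oak 34%, alder 30% and ash 27%. It holds that “the tank holds about 15–20 mM unreacted starting material, which protects the target”, and its alder figure stands higher than mine.

The flask gives oak: oak 33.5%, alder 24.4%, ash 25.8%.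

    target → over-reaction product (k = 0.00920 s⁻¹)
    starting material + free catalyst ⇌ catalyst intermediate A (K = 24.0 M⁻¹, k = 590 M⁻¹ s⁻¹)
    catalyst intermediate A → catalyst intermediate B (k = 6.00 s⁻¹)
    catalyst intermediate B ⇌ free catalyst + target (K = 0.190 M, k = 11.0 s⁻¹)

Alder lies 5.6 percentage points below the forecast and 0.100 points above my reckoning. Its mean stay of 4.0 min is longer than the target's half-life of 1.3 min, at 3.19 half-lives. With my lifetime, 24.4% corresponds to about 80.2% converted in alder. Oak, left until 40.0 min, stands 20.6 lifetimes past its workup, and its target is 0%.

(The earlier runs and the new flask are calculated from invented constants; noise was put on by code.)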